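## Retrosynthetic overview

1. The α-methylene-γ-lactone is closed last by palladium-catalysed cyclocarbonylation of a cis-2-ethynylcyclohexenol; the C6 ester comes from simple acylation.
2. C6–OH and the C1 hydroxypropyl terminus come from Baeyer–Villiger opening (retention at C6) and reduction of a temporary cyclohexanone ring, which is the original carvone ring.
3. Ring B (C5=C10, C6, C7, C8) is formed in the key step, an ester-tethered intramolecular Diels–Alder reaction of a dienyl (E)-3-borylacrylate. C–B then becomes C8–O, and C7 is equilibrated at the aldehyde stage.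
4. The diene comes from Stille coupling of a dihydrocarvone enol triflate (isopropenyl converted to OH by ozonolysis/Criegee rearrangement) with a 2-stannylallyl silyl ether. The dienophile is attached with Mitsunobu inversion.
5. Ring order: carvone ring (bought, used as template) → ring B plus a transient γ-lactone (Diels–Alder) → template ring opened → α-methylene-γ-lactone.

Assumption: (S)-(+)-carvone, silyl ether 7 and boryl acid 10 are bought; atom labels C1–C14 follow 1,10-seco-eudesmane numbering (C6 = methacryloyloxy carbon, C7/C8 = lactone ring fusion, C5=C10 = ring alkene, C4 = methyl-bearing side-chain carbon, C1 = side-chain CH2OH, C14 = ring CH2OH, C11 = lactone α-carbon).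

## Route

Step 1
Reactants: 1 (S)-(+)-carvone
Product: 2 (2S,5S)-2-methyl-5-(prop-1-en-2-yl)cyclohexan-1-one (trans-dihydrocarvone)
Conditions: LiBH(sBu)3, THF, −78 °C; then NaOMe (cat.), MeOH, rt
Reagents that add atoms: none
Why: Conjugate (1,4) hydride reduction followed by base equilibration places the new methyl-bearing carbon (C4) equatorial and trans to the isopropenyl group, so the bought stereocentre fixes C4 as S (minor cis isomer removed by chromatography).

Step 2
Reactants: 2 trans-dihydrocarvone
Product: 3 (3S,6S)-6-methyl-3-(prop-1-en-2-yl)cyclohex-1-en-1-yl trifluoromethanesulfonate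
Conditions: LiN(iPr)2, THF, −78 °C; then PhNTf2, −78 → 0 °C
Reagents that add atoms: N-phenylbis(trifluoromethanesulfonimide), O=S(=O)(N(c1ccccc1)S(=O)(=O)C(F)(F)F)C(F)(F)F
Why: Kinetic deprotonation at the less substituted α-CH2 and O-sulfonylation (enol triflate formation) mark the future diene carbon C5 without touching the C4 stereocentre.

Step 3
Reactants: 3 enol triflate
Product: 6 (3S,6S)-3-hydroxy-6-methylcyclohex-1-en-1-yl trifluoromethanesulfonate, via methoxy hydroperoxide 4 (not isolated), via allylic acetate 5 (not isolated)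
Conditions: O3, CH2Cl2/MeOH, −78 °C; Ac2O, Et3N, DMAP (cat.), 0 °C → rt; then K2CO3 (cat.), MeOH, 0 °C
Reagents that add atoms: ozone, O=[O+][O-]
Why: Ozone attacks only the electron-rich isopropenyl group (the triflyloxy alkene is deactivated), the Criegee rearrangement of the peracetate replaces C–C by C–O with retention at C1, and methanolysis frees the alcohol.

Step 4
Reactants: 7 tert-butyldimethyl(prop-2-yn-1-yloxy)silane
Product: 8 tributyl{3-[(tert-butyldimethylsilyl)oxy]prop-1-en-2-yl}stannane
Conditions: Bu3SnH, Mo(CO)3(CNtBu)3 (cat.), hydroquinone, THF, 55 °C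
Reagents that add atoms: tributyltin hydride, CCCC[SnH](CCCC)CCCC
Why: Molybdenum-catalysed hydrostannation of propargylic ethers is α-selective and gives the 2-stannyl (1,1-disubstituted) allyl ether that carries C10, C9 and C14.

Step 5
Reactants: 6 hydroxy enol triflate; 8 alkenylstannane
Product: 9 (1S,4S)-3-{3-[(tert-butyldimethylsilyl)oxy]prop-1-en-2-yl}-4-methylcyclohex-2-en-1-ol
Conditions: Pd(PPh3)4 (cat.), CuI (cat.), LiCl, DMF, 45 °C
Reagents that add atoms: none
Why: Stille cross-coupling of the enol triflate with the alkenylstannane builds the 2,3-disubstituted diene C6=C5–C10=C9 with both alkene positions defined.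

Step 6
Reactants: 9 dienol; 10 (E)-3-(4,4,5,5-tetramethyl-1,3,2-dioxaborolan-2-yl)prop-2-enoic acid
Product: 11 (1R,4S)-3-{3-[(tert-butyldimethylsilyl)oxy]prop-1-en-2-yl}-4-methylcyclohex-2-en-1-yl (E)-3-(4,4,5,5-tetramethyl-1,3,2-dioxaborolan-2-yl)prop-2-enoate
Conditions: PPh3, DIAD, THF, 0 °C → rt
Reagents that add atoms: none
Why: Mitsunobu esterification proceeds with SN2 inversion at the allylic carbinol C1, so the dienophile is tethered on the same ring face as the C4 methyl group.

Step 7
Reactants: 11 dienyl borylacrylate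
Product: 12 tricyclic boryl γ-lactone (C1–O–C11(=O)–C7 lactone; Bpin at C8 trans to the C7 carbonyl; C5=C10 alkene)
Conditions: toluene (0.01 M), BHT, 150 °C, sealed tube
Reagents that add atoms: none
Why: In this intramolecular Diels–Alder reaction the three-atom ester tether can only deliver the acrylate to the diene face bearing C1–O (cis-fused γ-lactone), which sets C6 and C7; the E-alkene puts boron at C8 trans to the C7 carbonyl, and the tetrasubstituted C5=C10 alkene forms directly.

Step 8
Reactants: 12 tricyclic boryl lactone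
Product: 13 tricyclic hydroxy γ-lactone (C8–OH)
Conditions: NaBO3·4H2O, THF/H2O, rt
Reagents that add atoms: sodium perborate, [Na+].[O-]OB=O
Why: Perborate oxidation of the secondary alkylboronate occurs by 1,2-migration from boron to oxygen with retention, giving the C8 oxygen in its final configuration.

Step 9
Reactants: 13 hydroxy lactone
Product: 14 tricyclic triethylsilyloxy γ-lactone
Conditions: TESOTf, 2,6-lutidine, CH2Cl2, −78 °C
Reagents that add atoms: triethylsilyl trifluoromethanesulfonate, CC[Si](CC)(CC)OS(=O)(=O)C(F)(F)F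
Why: Silylation masks the axial C8 hydroxyl so that it stays distinct from the C6 and C1 hydroxyls unveiled later.

Step 10
Reactants: 14 silyloxy lactone
Product: 15 tricyclic lactol (C11 hemiacetal)
Conditions: iBu2AlH, CH2Cl2, −78 °C
Reagents that add atoms: none
Why: Half-reduction of the γ-lactone with the aluminium hydride at low temperature stops at the lactol, a masked C11 aldehyde.

Step 11
Reactants: 15 lactol
Product: 17 alkynol (C7 ethynyl trans to the C6–C1 bond and cis to C8–OTES; free C1–OH), via epimerised hydroxy aldehyde 16 (not isolated)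
Conditions: K2CO3, MeOH, rt; then MeC(O)C(N2)P(O)(OMe)2, rt
Reagents that add atoms: dimethyl (1-diazo-2-oxopropyl)phosphonate, CC(=O)C(=[N+]=[N-])P(=O)(OC)OC
Why: The ring-opened aldehyde epimerises at C7 to the equatorial isomer (the fused carvone ring holds C6–C1 pseudo-equatorial, so the formyl group moves trans to it and cis to the axial C8 oxygen); this isomer cannot re-close and is homologated to the terminal alkyne by the Ohira–Bestmann (Seyferth–Gilbert) reaction.

Step 12
Reactants: 17 alkynol
Product: 18 bicyclic β,γ-unsaturated ketone (C1 ketone)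
Conditions: Dess–Martin periodinane, pyridine, CH2Cl2, 0 °C
Reagents that add atoms: none
Why: Buffered Dess–Martin oxidation turns the C1 carbinol, whose configuration has done its work, into the ketone needed to excise the template ring, without conjugating the C5=C10 alkene.

Step 13
Reactants: 18 ketone
Product: 19 bicyclic ε-lactone (C6–O–C1(=O))
Conditions: Me3SiOOSiMe3, TMSOTf (cat.), CH2Cl2, −78 → −30 °C
Reagents that add atoms: bis(trimethylsilyl) peroxide, C[Si](C)(C)OO[Si](C)(C)C
Why: This Baeyer–Villiger variant spares alkenes; the allylic methine C6 migrates in preference to the CH2 and with retention, turning the C6–C1 bond into the C6–O bond of the target.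

Step 14
Reactants: 19 ε-lactone
Product: 20 diol (C6–OH and C1–OH)
Conditions: LiAlH4, THF, 0 °C
Reagents that add atoms: none
Why: Hydride reduction of the lactone opens the former carvone ring and releases the secondary C6 alcohol and the primary C1 alcohol of the side chain.

Step 15
Reactants: 20 diol
Product: 21 C1 tert-butyldimethylsilyl ether (C6–OH free)
Conditions: TBSCl (1.05 equiv), imidazole, CH2Cl2, −20 °C
Reagents that add atoms: tert-butyldimethylsilyl chloride, CC(C)(C)[Si](C)(C)Cl
Why: Silylation discriminates the unhindered primary C1 hydroxyl from the hindered allylic C6 hydroxyl.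

Step 16
Reactants: 21 mono-silyl ether
Product: 22 C6 methacrylate
Conditions: methacryloyl chloride, Et3N, DMAP (cat.), CH2Cl2, 0 °C
Reagents that add atoms: methacryloyl chloride, CC(=C)C(=O)Cl
Why: DMAP-catalysed acylation esterifies the only free hydroxyl (C6) with retention of configuration.

Step 17
Reactants: 22 methacrylate
Product: 23 alkynyl triol methacrylate (free C1, C14 and C8 hydroxyls)
Conditions: HF·pyridine, THF, 0 °C → rt
Reagents that add atoms: none
Why: Fluoride-mediated desilylation removes the three silyl ethers while the ester and the alkyne are untouched.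

Step 18
Reactants: 23 alkynyl triol
Product: 24 (3aR,4S,7aR)-5-[(2S)-5-hydroxypentan-2-yl]-6-(hydroxymethyl)-3-methylidene-2-oxo-2,3,3a,4,7,7a-hexahydro-1-benzofuran-4-yl 2-methylprop-2-enoate (CNP0142089.2)
Conditions: PdCl2 (cat.), SnCl2 (cat.), PPh3 (cat.), CO (7 atm), MeCN, 75 °C
Reagents that add atoms: carbon monoxide, [C-]#[O+]
Why: Norton-type palladium-catalysed cyclocarbonylation of the cis-homopropargylic alcohol (alkoxycarbonyl-palladium adds syn across the alkyne) closes the α-methylene-γ-butyrolactone without touching C7 or C8.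

## Compound list

1 | (S)-(+)-carvone, (5S)-2-methyl-5-(prop-1-en-2-yl)cyclohex-2-en-1-one | CC1=CC[C@H](C(C)=C)CC1=O | starting material
2 | (2S,5S)-2-methyl-5-(prop-1-en-2-yl)cyclohexan-1-one (trans-dihydrocarvone) | C[C@H]1CC[C@H](C(C)=C)CC1=O | intermediate
3 | (3S,6S)-6-methyl-3-(prop-1-en-2-yl)cyclohex-1-en-1-yl trifluoromethanesulfonate | C[C@H]1CC[C@H](C(C)=C)C=C1OS(=O)(=O)C(F)(F)F | intermediate
4 | methoxy hydroperoxide: (3S,6S)-3-(1-hydroperoxy-1-methoxyethyl)-6-methylcyclohex-1-en-1-yl trifluoromethanesulfonate (side-chain epimers) | C[C@H]1CC[C@H](C(C)(OC)OO)C=C1OS(=O)(=O)C(F)(F)F | intermediate (not isolated)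
5 | allylic acetate: (1S,4S)-4-methyl-3-{[(trifluoromethyl)sulfonyl]oxy}cyclohex-2-en-1-yl acetate | C[C@H]1CC[C@H](OC(C)=O)C=C1OS(=O)(=O)C(F)(F)F | intermediate (not isolated)
6 | (3S,6S)-3-hydroxy-6-methylcyclohex-1-en-1-yl trifluoromethanesulfonate (OH trans to CH3) | C[C@H]1CC[C@H](O)C=C1OS(=O)(=O)C(F)(F)F | intermediate
7 | tert-butyldimethyl(prop-2-yn-1-yloxy)silane | C#CCO[Si](C)(C)C(C)(C)C | starting material
8 | tributyl{3-[(tert-butyldimethylsilyl)oxy]prop-1-en-2-yl}stannane | C=C(CO[Si](C)(C)C(C)(C)C)[Sn](CCCC)(CCCC)CCCC | intermediate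
9 | (1S,4S)-3-{3-[(tert-butyldimethylsilyl)oxy]prop-1-en-2-yl}-4-methylcyclohex-2-en-1-ol (OH trans to CH3) | C[C@H]1CC[C@H](O)C=C1C(=C)CO[Si](C)(C)C(C)(C)C | intermediate
10 | (E)-3-(4,4,5,5-tetramethyl-1,3,2-dioxaborolan-2-yl)prop-2-enoic acid | OC(=O)/C=C/B1OC(C)(C)C(C)(C)O1 | starting material
11 | (1R,4S)-3-{3-[(tert-butyldimethylsilyl)oxy]prop-1-en-2-yl}-4-methylcyclohex-2-en-1-yl (E)-3-(pinacolboryl)prop-2-enoate (ester oxygen cis to CH3) | C[C@H]1CC[C@@H](OC(=O)/C=C/B2OC(C)(C)C(C)(C)O2)C=C1C(=C)CO[Si](C)(C)C(C)(C)C | intermediate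
12 | tricyclic boryl γ-lactone: C1–O–C11(=O)–C7 lactone cis-fused to the carvone ring and to ring B; C4 methyl, C1–O and C6–C7 on one face; C8–Bpin trans to the C7 carbonyl; C5=C10 alkene; C14–OTBS | O=C1O[C@@H]2CC[C@H](C)C3=C(CO[Si](C)(C)C(C)(C)C)C[C@@H](B4OC(C)(C)C(C)(C)O4)[C@H]1[C@H]23 | intermediate
13 | tricyclic hydroxy γ-lactone (C8–OH in place of Bpin, same configuration) | O=C1O[C@@H]2CC[C@H](C)C3=C(CO[Si](C)(C)C(C)(C)C)C[C@@H](O)[C@H]1[C@H]23 | intermediate
14 | tricyclic triethylsilyloxy γ-lactone (C8–OTES) | O=C1O[C@@H]2CC[C@H](C)C3=C(CO[Si](C)(C)C(C)(C)C)C[C@@H](O[Si](CC)(CC)CC)[C@H]1[C@H]23 | intermediate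
15 | tricyclic lactol (C11 hemiacetal, anomers) | OC1O[C@@H]2CC[C@H](C)C3=C(CO[Si](C)(C)C(C)(C)C)C[C@@H](O[Si](CC)(CC)CC)[C@H]1[C@H]23 | intermediate
16 | epimerised hydroxy aldehyde (C7–CHO trans to C6–C1, cis to C8–OTES; C1–OH) | O[C@@H]1CC[C@H](C)C2=C(CO[Si](C)(C)C(C)(C)C)C[C@@H](O[Si](CC)(CC)CC)[C@@H](C=O)[C@H]12 | intermediate (not isolated)
17 | alkynol (C7 ethynyl trans to C6–C1, cis to C8–OTES; C1–OH) | O[C@@H]1CC[C@H](C)C2=C(CO[Si](C)(C)C(C)(C)C)C[C@@H](O[Si](CC)(CC)CC)[C@@H](C#C)[C@H]12 | intermediate
18 | bicyclic β,γ-unsaturated ketone (C1 ketone; C5=C10 alkene) | O=C1CC[C@H](C)C2=C(CO[Si](C)(C)C(C)(C)C)C[C@@H](O[Si](CC)(CC)CC)[C@@H](C#C)[C@H]12 | intermediate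
19 | bicyclic ε-lactone (C6–O–C1(=O); C6–O trans to the C7 ethynyl group) | O=C1CC[C@H](C)C2=C(CO[Si](C)(C)C(C)(C)C)C[C@@H](O[Si](CC)(CC)CC)[C@@H](C#C)[C@@H]2O1 | intermediate
20 | diol (C6–OH, C1–OH; C8–OTES; C14–OTBS) | OCCC[C@H](C)C1=C(CO[Si](C)(C)C(C)(C)C)C[C@@H](O[Si](CC)(CC)CC)[C@@H](C#C)[C@@H]1O | intermediate
21 | C1 tert-butyldimethylsilyl ether with free C6–OH | CC(C)(C)[Si](C)(C)OCCC[C@H](C)C1=C(CO[Si](C)(C)C(C)(C)C)C[C@@H](O[Si](CC)(CC)CC)[C@@H](C#C)[C@@H]1O | intermediate
22 | C6 methacrylate (fully silylated) | CC(C)(C)[Si](C)(C)OCCC[C@H](C)C1=C(CO[Si](C)(C)C(C)(C)C)C[C@@H](O[Si](CC)(CC)CC)[C@@H](C#C)[C@@H]1OC(=O)C(C)=C | intermediate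
23 | alkynyl triol methacrylate (C8–OH cis to the C7 ethynyl group) | OCCC[C@H](C)C1=C(CO)C[C@@H](O)[C@@H](C#C)[C@@H]1OC(=O)C(C)=C | intermediate
24 | (3aR,4S,7aR)-5-[(2S)-5-hydroxypentan-2-yl]-6-(hydroxymethyl)-3-methylidene-2-oxo-2,3,3a,4,7,7a-hexahydro-1-benzofuran-4-yl 2-methylprop-2-enoate | C=C(C)C(=O)O[C@@H]1C([C@@H](C)CCCO)=C(CO)C[C@H]2OC(=O)C(=C)[C@@H]12 | target

## Step count and risks

Total step count: 18. Longest linear sequence: 17 steps (1 → 2 → 3 → 6 → 9 → 11 → 12 → … → 24; step 4 is the side branch).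

Three steps most likely to fail, each with a fallback:

**Step 7 (ester-tethered intramolecular Diels–Alder).** Dienyl esters prefer the unreactive ester conformation, and the allylic ester may decompose before it cyclises. The fallback sets out from 9 and comes back at 18.
- Dienol 9 is acetylated (Ac2O, pyridine) to the diene acetate F1.
- F1 is heated with (E)-3-(pinacolboryl)acrolein in toluene at 80 °C. Addition on the face away from the pseudoaxial acetoxy group, which sits next to the bond-forming diene terminus, gives the endo adduct F2 (formyl at C7 cis to C6–C1, boryl at C8 trans to the formyl group).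
- K2CO3 in MeOH epimerises C7 and removes the acetate; the Ohira–Bestmann reagent added to the same flask gives the alkynol F3. Its C1 configuration is opposite to that of 17, which does not matter.
- Dess–Martin oxidation gives the boryl ketone F4, NaBO3 oxidation gives the hydroxy ketone F5, and silylation with TESOTf and 2,6-lutidine leads to 18.
- In this variant the face selectivity rests on sterics only: the C4 methyl opposes the acetoxy group, so a mixture is possible and the wrong-face adduct would have to be separated.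

**Step 13 (chemoselective Baeyer–Villiger oxidation).** The β,γ-unsaturated ketone may slip into conjugation under the Lewis acid, or the peroxide may attack the C5=C10 alkene. The fallback sets out from 18 and comes back at 19.
- Ketone 18 is treated with excess mCPBA and NaHCO3 in CH2Cl2, which deliberately performs both the Baeyer–Villiger reaction and the epoxidation of the tetrasubstituted alkene, giving the epoxy lactone F6.
- The epoxide is removed again with the low-valent tungsten reagent made from WCl6 and nBuLi in THF, which returns the alkene and gives 19.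

**Step 18 (cyclocarbonylation of the free alkynyl triol).** The two primary hydroxyls and the methacrylate may interfere with the palladium catalyst. The fallback sets out from 22 and comes back at 24.
- Markovnikov iodoboration of the alkyne of 22 with B-iodo-9-borabicyclo[3.3.1]nonane in pentane at −20 °C, then protonolysis with AcOH, gives the 2-iodoalkene F7.
- HF·pyridine removes the three silyl groups to give the iodo triol F8.
- Carbonylative lactonisation through an acyl-palladium species (Pd(PPh3)2Cl2 cat., CO 1 atm, K2CO3, THF, 50 °C) closes the α-methylene lactone with the cis C8 hydroxyl and gives 24.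

Further compounds

F1 | step 7 | diene acetate, (1S,4S)-3-{3-[(tert-butyldimethylsilyl)oxy]prop-1-en-2-yl}-4-methylcyclohex-2-en-1-yl acetate | C[C@H]1CC[C@H](OC(C)=O)C=C1C(=C)CO[Si](C)(C)C(C)(C)C
F2 | step 7 | endo adduct (C1–OAc; C7–CHO cis to C6–C1; C8–Bpin trans to CHO) | CC(=O)O[C@H]1CC[C@H](C)C2=C(CO[Si](C)(C)C(C)(C)C)C[C@@H](B3OC(C)(C)C(C)(C)O3)[C@H](C=O)[C@H]12
F3 | step 7 | alkynol (C1 epimer series; C7 ethynyl trans to C6–C1; C8–Bpin) | O[C@H]1CC[C@H](C)C2=C(CO[Si](C)(C)C(C)(C)C)C[C@@H](B3OC(C)(C)C(C)(C)O3)[C@@H](C#C)[C@H]12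
F4 | step 7 | boryl ketone (C1 ketone; C8–Bpin) | O=C1CC[C@H](C)C2=C(CO[Si](C)(C)C(C)(C)C)C[C@@H](B3OC(C)(C)C(C)(C)O3)[C@@H](C#C)[C@H]12
F5 | step 7 | hydroxy ketone (C1 ketone; C8–OH) | O=C1CC[C@H](C)C2=C(CO[Si](C)(C)C(C)(C)C)C[C@@H](O)[C@@H](C#C)[C@H]12
F6 | step 13 | epoxy lactone (ε-lactone with C5–C10 epoxide, epoxide face unassigned) | O=C1CC[C@H](C)C23OC2(CO[Si](C)(C)C(C)(C)C)C[C@@H](O[Si](CC)(CC)CC)[C@@H](C#C)[C@@H]3O1
F7 | step 18 | 2-iodoalkene (C7 bears a 1-iodovinyl group; otherwise as 22) | CC(C)(C)[Si](C)(C)OCCC[C@H](C)C1=C(CO[Si](C)(C)C(C)(C)C)C[C@@H](O[Si](CC)(CC)CC)[C@@H](C(I)=C)[C@@H]1OC(=O)C(C)=C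
F8 | step 18 | iodo triol (C7 1-iodovinyl; free C1, C14 and C8 hydroxyls) | OCCC[C@H](C)C1=C(CO)C[C@@H](O)[C@@H](C(I)=C)[C@@H]1OC(=O)C(C)=C
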